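**The leftover.** In Saturday's flask at 25.0 min, target and isomer of the product together hold 11.0% of the substrate charged, and the rest of the charge stands outside these readings. The question below sets that leftover aside and asks how the arrived part divides, which makes it a question about the age of target.

| flask | substrate | partner | remark | time |
|---|---|---|---|---|
| Saturday's | 0.10 M | 0.090 M | run made earlier |  |
| Tuesday's | 0.050 M | 0.090 M | run made earlier |  |
| Friday's | 0.075 M | 0.090 M | run made earlier |  |
| Wednesday's | 0.10 M | 0.045 M | run made earlier |  |
| east | 0.10 M (fed, over 12.5 min) | 0.0900 M | a stirred flask in which substrate is dosed at a steady rate over 12.5 min without added volume, worked up at 25 min | 25 min |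
| north-west | 0.10 M | 0.0900 M | one stirred flow tank at steady state, fed with the mixture as stated, mean residence time 25 min |  |
| south | 0.10 M | 0.0900 M | everything together in a closed stirred flask, run for 25 min | 25 min |
| north | 0.10 M | 0.0900 M | a single well-mixed tank run continuously and read at steady state, 75.0 min in it on average |  |

| run | time / min | target / % | isomer of the product / % |
|---|---|---|---|
| Saturday's | 2.00 | 0.1 | 0 |
| Saturday's | 3.00 | 1.0 | 0 |
| Saturday's | 5.00 | 1.6 | 0.4 |
| Saturday's | 8.00 | 3.9 | 1.3 |
| Saturday's | 10.0 | 4.4 | 2.2 |
| Saturday's | 15.0 | 4.7 | 4.1 |
| Saturday's | 25.0 | 5.0 | 6.0 |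
| Tuesday's | 0.833 | 0.2 | 0.7 |
| Tuesday's | 2.50 | 0.7 | 0 |
| Tuesday's | 4.00 | 0.9 | 0 |
| Tuesday's | 6.00 | 3.3 | 1.6 |
| Tuesday's | 10.0 | 4.1 | 1.4 |
| Tuesday's | 12.0 | 4.6 | 2.6 |
| Tuesday's | 15.0 | 5.7 | 3.6 |
| Friday's | 2.00 | 0 | 1.1 |
| Friday's | 4.00 | 0.8 | 0 |
| Friday's | 6.00 | 3.5 | 0.5 |
| Friday's | 8.00 | 3.5 | 1.4 |
| Friday's | 10.0 | 3.6 | 1.5 |
| Friday's | 12.0 | 4.8 | 3.1 |
| Friday's | 15.0 | 4.3 | 3.9 |
| Wednesday's | 1.33 | 0.3 | 0 |
| Wednesday's | 2.50 | 0 | 0.1 |
| Wednesday's | 4.00 | 1.1 | 0.6 |
| Wednesday's | 8.00 | 3.8 | 0.5 |
| Wednesday's | 15.0 | 6.7 | 3.8 |

(each reading ± 0.5 percentage points)

- the stated concentrations are those of everything mixed, before any reaction; amounts are the same in each set-up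
- the feed brings no volume worth counting
- the earlier runs were made in a closed, stirred flask

- the set-up with the highest share of target in all that became target or isomer of the product, at the outlet or at the end ("none" if the first two lie within 2 percentage points) (east / north-west / south / north / none)
- share of target in all that became target or isomer of the product, at the outlet or at the end, east
- share of target in all that became target or isomer of the product, at the outlet or at the end, north-west
- share of target in all that became target or isomer of the product, at the outlet or at the end, south
- share of target in all that became target or isomer of the product, at the outlet or at the end, north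

**The clock.** Target formed steadily has a mean age of half the elapsed time, and early on the ratio of isomer to target is that age counted in lifetimes. Saturday's pair at 10.0 min so reads 10.0 min for the target lifetime, the mean time target lasts before turning into isomer.

**Lower bound.** If target leaves by that one road, a tank's share is one over one plus its residence time in lifetimes. That gives 28.6% for north-west and 11.8% for north.

**Upper bound.** Saturday's flask is south's recipe, and its last pair reads a share of 45.5%. Target leaving a tank should have about the residence time as its mean age, 25 min in north-west against 12.5 min in that flask, so this reading, with its scatter, should cap both tanks. The readings stop at 25.0 min, short of north's 75.0 min, so for north the cap stands on no reading of its own time. East receives its substrate over 12.5 min of 25 min, so its target is younger and its share should exceed the cap.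

**The forecast.** It reads “substrate → target → isomer, with first-order isomerisation” and gives 52% for east, 34% for north-west, 45% for south and 15% for north, naming east best. Both tank values lie inside the bracket, a little above my lower bounds.

**The flask.** East gives 53.5%, north-west 46.9%, south 45.8% and north 38.0%, so east is best. North lies inside the bracket, and north-west stands just above a cap of 45.5% that was itself read from scattered readings.

    substrate ⇌ intermediate A (K = 0.320, k = 0.290 min⁻¹)
    partner + intermediate A ⇌ intermediate B (K = 7.50 M⁻¹, k = 0.770 M⁻¹ min⁻¹)
    substrate ⇌ intermediate C (K = 1.60, k = 0.0590 min⁻¹)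
    intermediate C → target (k = 0.0610 min⁻¹)
    intermediate B ⇌ intermediate D (K = 0.180, k = 0.930 min⁻¹)
    intermediate A → decomposed reagent (k = 2.50 min⁻¹)
    target ⇌ isomer of the product (K = 2.10, k = 0.0980 min⁻¹)

**The floor.** The forward half-life of target, 7.1 min, is short against the 25 min of south, and the target–isomer balance of the scheme corresponds to a share of 32.3%. Counted in lifetimes, the north tank holds target for 7.50 on average and gives 38.0%, while the east flask left for 250 min has run 25.0 lifetimes and gives 32.3%.

The numbers in the tables come from a simulation for substances that don't exist; scatter was added.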